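**Retrosynthetic overview**

1. Ring numbering: C1 (C=O next to the chain), C2 (nonadecyl), C3 (H), C4 (C=O), C5, C6. The route rests on the trisubstituted C2=C3 double bond of the six-membered ring, which lies between the two oxygen-bearing carbons C1 and C4.
2. 15 ⇐ 14 ⇐ 13 ⇐ 12: only oxidation-state changes (hydroquinone oxidation, tautomerisation, double alcohol oxidation), so the ring can be built as a cyclohex-2-ene-1,4-diol.
3. 12 ⇐ 11: the C2=C3 bond is cut by ring-closing metathesis of a 1,7-diene (chain-bearing 1,1-disubstituted alkene plus vinyl carbinol). The single ring is formed here, in step 5.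
4. 11 ⇐ 10 + 9 (C1–C2 bond, 1-alkylvinyl Grignard addition to a lactol); 9 ⇐ 8 ⇐ 5 + 6 (C4–C5 bond, Grignard addition to acrolein); 10 ⇐ 4 ⇐ 1 + 2 (allylic substitution).

Key step: step 5

Remark: the target is achiral. The carbinol and hemiacetal centres of 8, 9, 11 and 12 are carried as stereoisomer mixtures because each of these carbons ends as an sp2 carbon.

**Route**

Step 1
Reactants: 1 1-bromooctadecane; 2 2,3-dibromopropene
Product: 4 2-bromohenicos-1-ene, via octadecylmagnesium bromide 3 (not isolated)
Conditions: Mg, THF, 45 °C; then 2 (1.3 equiv), CuBr·SMe2 (5 mol %), THF, 0 °C → rt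
Reagents that add atoms: none
Why: Copper-catalysed allylic substitution of the alkyl Grignard reagent on 2,3-dibromopropene (SN2 and SN2' lead to the same product) should replace only the allylic bromide, because the vinylic C–Br bond does not react with Grignard reagents in the absence of nickel or palladium.

Step 2
Reactants: 5 2-(2-bromoethyl)-1,3-dioxolane; 6 acrolein
Product: 8 5-(1,3-dioxolan-2-yl)pent-1-en-3-ol (racemic), via [2-(1,3-dioxolan-2-yl)ethyl]magnesium bromide 7 (not isolated)
Conditions: Mg, THF, 25–30 °C; then 6, THF, −78 → 0 °C; sat. aq NH4Cl
Reagents that add atoms: none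
Why: Grignard 1,2-addition to the aldehyde of acrolein, with the reagent formed below 30 °C because it decomposes on warming, should give the secondary allylic alcohol, whose single stereocentre is left uncontrolled since that carbon later becomes a quinone carbonyl.

Step 3
Reactants: 8 5-(1,3-dioxolan-2-yl)pent-1-en-3-ol
Product: 9 5-ethenyloxolan-2-ol (lactol, mixture of anomers, in equilibrium with 4-hydroxyhex-5-enal)
Conditions: 1 M aq HCl, THF, rt
Reagents that add atoms: water, O
Why: Acid-catalysed acetal hydrolysis, helped by participation of the γ-hydroxyl group, should free the aldehyde, which rests as the five-membered lactol with an uncontrolled hemiacetal centre that is of no consequence.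

Step 4
Reactants: 4 2-bromohenicos-1-ene; 9 5-ethenyloxolan-2-ol
Product: 11 2-nonadecylocta-1,7-diene-3,6-diol (mixture of diastereomers), via (henicos-1-en-2-yl)magnesium bromide 10 (not isolated)
Conditions: Mg, THF, 45 °C; then 9 (0.4 equiv relative to 4), THF, 0 → 40 °C; sat. aq NH4Cl
Reagents that add atoms: none
Why: Grignard addition to a lactol, in which the first equivalent of the 1-alkylvinyl Grignard reagent deprotonates the hemiacetal, the magnesium lactolate opens to the alkoxy aldehyde and a second equivalent adds to its carbonyl group, should give the 1,4-diol as an unselective syn/anti mixture that is acceptable because both carbinol centres are oxidised later.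

Step 5
Reactants: 11 2-nonadecylocta-1,7-diene-3,6-diol
Product: 12 2-nonadecylcyclohex-2-ene-1,4-diol (cis/trans mixture)
Conditions: (H2IMes)(PCy3)Cl2Ru=CHPh (second-generation Grubbs catalyst, 5 mol %), CH2Cl2 (5 mM), 40 °C
Reagents that add atoms: none
Why: Initiation should transfer the ruthenium carbene from the benzylidene to the monosubstituted alkene of the vinyl carbinol; this carbene then engages the chain-bearing 1,1-disubstituted alkene of the same molecule to give a ruthenacyclobutane, whose fragmentation delivers the cyclohexene and a ruthenium methylidene that carries the cycle on. The closest known reaction type is ring-closing metathesis of 1,7-dienes having one 1,1-disubstituted end to trisubstituted cyclohexenes, unprotected allylic alcohols included. The carbocycle, the only ring of the target, closes as a six-membered ring through the new C2=C3 double bond, and loss of gaseous ethylene pulls the equilibrium towards the ring. No stereocentre is created; the two carbinol centres are not touched, and the cis/trans mixture converges once both become carbonyl carbons. The step needs intramolecular closure to be preferred over acyclic diene metathesis oligomers and over hydride-mediated double-bond migration that would turn the allylic alcohols into ketones; high dilution, the strain-free six-membered ring, the inability of the 1,1-disubstituted alkene to homodimerise and the reversibility of any dimerisation at the vinyl carbinol end work in its favour.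

Step 6
Reactants: 12 2-nonadecylcyclohex-2-ene-1,4-diol
Product: 13 2-nonadecylcyclohex-2-ene-1,4-dione
Conditions: Dess–Martin periodinane (2.4 equiv), CH2Cl2, 0 °C → rt
Reagents that add atoms: none
Why: Dess–Martin oxidation should convert both secondary allylic alcohols into ketones under nearly neutral conditions without touching the trisubstituted alkene, and it removes both stereocentres.

Step 7
Reactants: 13 2-nonadecylcyclohex-2-ene-1,4-dione
Product: 14 2-nonadecylbenzene-1,4-diol
Conditions: TsOH·H2O (10 mol %), THF, rt, under Ar
Reagents that add atoms: none
Why: Acid-catalysed keto–enol tautomerisation of the cyclohex-2-ene-1,4-dione (two enolisations) is driven by the gain of aromaticity and should give the alkylhydroquinone.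

Step 8
Reactants: 14 2-nonadecylbenzene-1,4-diol
Product: 15 2-nonadecylcyclohexa-2,5-diene-1,4-dione (2-nonadecyl-1,4-benzoquinone)
Conditions: Ag2O (2 equiv), MgSO4, Et2O, rt
Reagents that add atoms: none
Why: Two-electron oxidation of a hydroquinone to the para-benzoquinone with Ag2O is a standard mild dehydrogenation that should leave the saturated side chain untouched.

**Compound list**

1 | 1-bromooctadecane | CCCCCCCCCCCCCCCCCCBr | starting material
2 | 2,3-dibromopropene | C=C(Br)CBr | starting material
3 | octadecylmagnesium bromide | CCCCCCCCCCCCCCCCCC[Mg]Br | intermediate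
4 | 2-bromohenicos-1-ene | C=C(Br)CCCCCCCCCCCCCCCCCCC | intermediate
5 | 2-(2-bromoethyl)-1,3-dioxolane | BrCCC1OCCO1 | starting material
6 | acrolein (prop-2-enal) | C=CC=O | starting material
7 | [2-(1,3-dioxolan-2-yl)ethyl]magnesium bromide | Br[Mg]CCC1OCCO1 | intermediate
8 | 5-(1,3-dioxolan-2-yl)pent-1-en-3-ol, racemic | C=CC(O)CCC1OCCO1 | intermediate
9 | 5-ethenyloxolan-2-ol, mixture of anomers | C=CC1CCC(O)O1 | intermediate
10 | (henicos-1-en-2-yl)magnesium bromide | C=C([Mg]Br)CCCCCCCCCCCCCCCCCCC | intermediate
11 | 2-nonadecylocta-1,7-diene-3,6-diol, mixture of diastereomers | C=C(CCCCCCCCCCCCCCCCCCC)C(O)CCC(O)C=C | intermediate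
12 | 2-nonadecylcyclohex-2-ene-1,4-diol, cis/trans mixture | OC1CCC(O)C(CCCCCCCCCCCCCCCCCCC)=C1 | intermediate
13 | 2-nonadecylcyclohex-2-ene-1,4-dione | O=C1CCC(=O)C(CCCCCCCCCCCCCCCCCCC)=C1 | intermediate
14 | 2-nonadecylbenzene-1,4-diol | Oc1ccc(O)c(CCCCCCCCCCCCCCCCCCC)c1 | intermediate
15 | 2-nonadecylcyclohexa-2,5-diene-1,4-dione | CCCCCCCCCCCCCCCCCCCC1=CC(=O)C=CC1=O | target

**Step count**

Total steps: 8. Longest linear sequence: 7 steps (steps 2 to 8, from 5 and 6).

**Steps most likely to fail**

Step 5 (ring-closing metathesis). As the catalyst decays, ruthenium hydride species can migrate the double bonds of the free allylic alcohols and turn them into saturated ketones. Intermolecular metathesis at the unhindered vinyl carbinol end can also outrun closure onto the hindered 1,1-disubstituted alkene, so that oligomers form in place of the cyclohexene. Fallback: the ring is taken from an arene and no ring closure is needed. It sets out from octadecylmagnesium bromide 3 (made from 1 as in step 1) and comes back to the route at hydroquinone 14. The Grignard reagent 3 would be added to commercial 2,5-dimethoxybenzaldehyde in THF at 0 °C to give 1-(2,5-dimethoxyphenyl)nonadecan-1-ol F1. Ionic hydrogenation of this electron-rich benzylic alcohol with Et3SiH and CF3CO2H in CH2Cl2 should remove the hydroxyl group and give 1,4-dimethoxy-2-nonadecylbenzene F2. BBr3 in CH2Cl2 (−78 °C → rt) should then cleave both methyl ethers to 14, which step 8 oxidises to 15.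

Step 4 (vinyl Grignard addition to the lactol). Part of the long-chain reagent is lost as a base, by protonation by the lactol and by enolisation of the opened hydroxy aldehyde. Opening of the magnesium lactolate may also be sluggish, so the addition may stop short of completion. Fallback: the roles of the two fragments are exchanged, so that the long-chain piece becomes the electrophile and a cheap vinyl reagent is the one used in excess. It sets out from Grignard reagents 10 and 7 and comes back at 11. Reagent 10 would be formylated with DMF (THF, 0 °C, then aqueous acid) to 2-methylidenehenicosanal F3. 1,2-Addition of 7 to this α-substituted enal should give 1-(1,3-dioxolan-2-yl)-4-methylidenetricosan-3-ol F4. Acetal hydrolysis as in step 3 should give the lipophilic, easily isolated lactol 5-(henicos-1-en-2-yl)oxolan-2-ol F5. Commercial vinylmagnesium bromide CH2=CHMgBr (3 equiv, THF, 0 °C → rt) should open F5 to 11.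

Step 3 (acetal hydrolysis and isolation of the lactol). Hydrolysis may stall at the mixed 2-(2-hydroxyethoxy)tetrahydrofuran acetal. The small, water-soluble and volatile lactol may be lost on extraction and concentration, or may condense with itself to a bis-lactol ether, so that little dry material reaches step 4. Fallback: the hydroxyl group is silylated, so that a free lipophilic aldehyde and not a lactol is the electrophile, and only a slight excess of the long-chain reagent is needed. It sets out from 8 and comes back at 11. Silylation of 8 with t-BuPh2SiCl and imidazole in DMF should give tert-butyl{[5-(1,3-dioxolan-2-yl)pent-1-en-3-yl]oxy}diphenylsilane F6. Hydrolysis of the dioxolane (2 M aq HCl, THF, rt), which the silyl ether should withstand, gives 4-[(tert-butyldiphenylsilyl)oxy]hex-5-enal F7. Addition of 10 (1.2 equiv, THF, 0 °C) should give 6-[(tert-butyldiphenylsilyl)oxy]-2-nonadecylocta-1,7-dien-3-ol F8. Bu4NF in THF then removes the silyl group to give 11.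

**Further compounds**

F1 | step 5 | 1-(2,5-dimethoxyphenyl)nonadecan-1-ol | COc1ccc(OC)c(C(O)CCCCCCCCCCCCCCCCCC)c1
F2 | step 5 | 1,4-dimethoxy-2-nonadecylbenzene | COc1ccc(OC)c(CCCCCCCCCCCCCCCCCCC)c1
F3 | step 4 | 2-methylidenehenicosanal | C=C(C=O)CCCCCCCCCCCCCCCCCCC
F4 | step 4 | 1-(1,3-dioxolan-2-yl)-4-methylidenetricosan-3-ol | C=C(CCCCCCCCCCCCCCCCCCC)C(O)CCC1OCCO1
F5 | step 4 | 5-(henicos-1-en-2-yl)oxolan-2-ol | C=C(CCCCCCCCCCCCCCCCCCC)C1CCC(O)O1
F6 | step 3 | tert-butyl{[5-(1,3-dioxolan-2-yl)pent-1-en-3-yl]oxy}diphenylsilane | C=CC(CCC1OCCO1)O[Si](c1ccccc1)(c1ccccc1)C(C)(C)C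
F7 | step 3 | 4-[(tert-butyldiphenylsilyl)oxy]hex-5-enal | C=CC(CCC=O)O[Si](c1ccccc1)(c1ccccc1)C(C)(C)C
F8 | step 3 | 6-[(tert-butyldiphenylsilyl)oxy]-2-nonadecylocta-1,7-dien-3-ol | C=C(CCCCCCCCCCCCCCCCCCC)C(O)CCC(C=C)O[Si](c1ccccc1)(c1ccccc1)C(C)(C)C
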